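**Retrosynthetic overview**
- The target is reached last by Suzuki propenylation at C5 and desilylation of a 5-bromo-2-aryl-3-methyl-2,3-dihydrobenzofuran.
- Key disconnection: C3–C3a and C2–O1 are made together in a palladium-catalysed enantioselective syn-oxyarylation ([3+2] annulation) of fragment B, an (E)-arylpropene, with fragment A, an o-iodophenol. This step sets both stereocentres (trans).
- Fragment A comes from catechol by mono-methylation, para-bromination and ortho-iodination.
- Fragment B comes from catechol by dimethylation, ortho-lithiation/oxidation, silylation and one-pot iridium C–H borylation/Suzuki coupling with (E)-1-bromopropene.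
- Ring order: rings A and B are the intact benzene rings of catechol; ring C (the dihydrofuran) is the only ring built, in the annulation.

Assumption: L* is the enantiomer of a TY-Phos-type tert-butanesulfinamide-derived monophosphine (Sadphos family) that delivers ring A to the Re face of the methyl-bearing alkene carbon; which antipode this is would be fixed in the first run, the mirror-image ligand giving the mirror-image product.

**Step 1**
Reactants: 1 catechol
Product: 2 2-methoxyphenol (guaiacol)
Conditions: MeI (1.0 equiv), K2CO3 (1.0 equiv), acetone, 56 °C; guaiacol separated from catechol and veratrole by extraction and distillation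
Reagents that add atoms: iodomethane, CI
Why: Williamson mono-O-methylation works because one equivalent of weak base mainly forms the more acidic catechol monoanion, so the mono-ether predominates.

**Step 2**
Reactants: 2 2-methoxyphenol
Product: 3 4-bromo-2-methoxyphenol
Conditions: NBS (1.0 equiv), MeCN, 0 °C to rt
Reagents that add atoms: N-bromosuccinimide, O=C1CCC(=O)N1Br
Why: Electrophilic aromatic bromination goes para to the free hydroxyl, the strongest activating group.

**Step 3**
Reactants: 3 4-bromo-2-methoxyphenol
Product: 4 4-bromo-2-iodo-6-methoxyphenol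
Conditions: NIS (1.05 equiv), TsOH·H2O (10 mol%), MeCN, 0 °C to rt
Reagents that add atoms: N-iodosuccinimide, O=C1CCC(=O)N1I
Why: Electrophilic aromatic iodination takes the only free position ortho to the hydroxyl because the para position is blocked by bromine.

**Step 4**
Reactants: 1 catechol
Product: 5 1,2-dimethoxybenzene (veratrole)
Conditions: MeI (2.5 equiv), K2CO3 (3 equiv), acetone, 56 °C
Reagents that add atoms: iodomethane, CI
Why: Exhaustive Williamson methylation of both phenols is straightforward with excess reagent.

**Step 5**
Reactants: 5 1,2-dimethoxybenzene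
Product: 8 2,3-dimethoxyphenol, via aryllithium 6 (not isolated), via dimethyl arylboronate 7 (not isolated)
Conditions: n-BuLi (1.1 equiv), TMEDA, Et2O, 0 °C to rt; B(OMe)3, −78 °C to rt; AcOH, 30% H2O2, 0 °C to rt
Reagents that add atoms: hydrogen peroxide, OO (oxygen of the product); n-butyllithium, [Li]CCCC (lithium of 6); trimethyl borate, COB(OC)OC (boron group of 7)
Why: Directed ortho-metalation next to a methoxy group, borylation and oxidative C–B to C–O migration give the 1,2,3-trioxygenated ring.

**Step 6**
Reactants: 8 2,3-dimethoxyphenol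
Product: 9 triisopropyl(2,3-dimethoxyphenoxy)silane
Conditions: TIPSCl (1.2 equiv), imidazole (2.5 equiv), DMF, rt
Reagents that add atoms: triisopropylsilyl chloride, CC(C)[Si](Cl)(C(C)C)C(C)C
Why: Silylation masks the phenol with a bulky group that blocks ortho borylation and survives base, phenoxides and palladium chemistry.

**Step 7**
Reactants: 9 triisopropyl(2,3-dimethoxyphenoxy)silane; 10 (E)-1-bromoprop-1-ene
Product: 12 triisopropyl{2,3-dimethoxy-5-[(E)-prop-1-en-1-yl]phenoxy}silane, via arylboronic pinacol ester 11 (not isolated)
Conditions: [Ir(OMe)(cod)]2 (1.5 mol%), dtbpy (3 mol%), B2pin2 (1.0 equiv), THF, 80 °C; volatiles off; then 10 (1.5 equiv), Pd(dppf)Cl2 (3 mol%), aq K3PO4, THF, 65 °C, sealed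
Reagents that add atoms: bis(pinacolato)diboron, CC1(C)OB(OC1(C)C)B1OC(C)(C)C(C)(C)O1 (boryl group of 11)
Why: Sterically controlled iridium-catalysed C–H borylation hits the only C–H with no ortho substituent (C5), and the Suzuki–Miyaura coupling keeps the E geometry of the alkenyl bromide.

**Step 8**
Reactants: 4 4-bromo-2-iodo-6-methoxyphenol; 12 triisopropyl{2,3-dimethoxy-5-[(E)-prop-1-en-1-yl]phenoxy}silane
Product: 13 {5-[(2S,3S)-5-bromo-7-methoxy-3-methyl-2,3-dihydro-1-benzofuran-2-yl]-2,3-dimethoxyphenoxy}triisopropylsilane
Conditions: 4 (1.2 equiv), Pd2(dba)3 (2.5 mol%), L* (11 mol%), K3PO4 (2 equiv), toluene, 60 °C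
Reagents that add atoms: none
Why: Proposed new method: enantioselective palladium-catalysed syn-oxyarylation ([3+2] heteroannulation) of an acyclic (E)-1-arylpropene with an o-iodophenol — zerovalent palladium inserts into C–I only (C–Br is slower at 60 °C); the chiral monophosphine steers syn-carbopalladation so that ring A adds to the Re face of the methyl-bearing carbon (C3 = S) while palladium sits on the benzylic carbon as an η3-benzyl species stabilised by the para-methoxy group; the potassium phenoxide then closes a six-membered oxapalladacycle, which blocks the bond rotation needed for β-hydride elimination, and stereoretentive C–O reductive elimination from divalent palladium sets C2 = S, so net syn addition across the E-alkene gives the trans ring; the closest known reaction types are the racemic Pd(OAc)2/Ag2CO3 Heck oxyarylation of chromenes and 1,2-dihydronaphthalenes with o-iodophenols and the enantioselective palladium/sulfinamide-phosphine Heck/Tsuji–Trost annulation of o-bromophenols with 1,3-dienes, neither shown enantioselectively on an acyclic 1,2-disubstituted styrene where the insertion itself sets the stereocentre.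

**Step 9**
Reactants: 13 {5-[(2S,3S)-5-bromo-7-methoxy-3-methyl-2,3-dihydro-1-benzofuran-2-yl]-2,3-dimethoxyphenoxy}triisopropylsilane; 14 (E)-prop-1-en-1-ylboronic acid
Product: 16 5-[(2S,3S)-7-methoxy-3-methyl-5-((E)-prop-1-en-1-yl)-2,3-dihydro-1-benzofuran-2-yl]-2,3-dimethoxyphenol (CNP0299956.1), via silyl ether 15 (not isolated)
Conditions: 14 (1.5 equiv), Pd(dppf)Cl2 (5 mol%), K2CO3 (3 equiv), dioxane/H2O 5:1, 80 °C; then TBAF (2 equiv), rt; NH4Cl work-up
Reagents that add atoms: none
Why: Suzuki–Miyaura coupling of the aryl bromide keeps the E geometry, and fluoride desilylation under non-acidic conditions leaves the acid-sensitive benzylic ether and both stereocentres untouched.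

**Compound list**
1 | catechol (benzene-1,2-diol) | Oc1ccccc1O | starting material
2 | 2-methoxyphenol (guaiacol) | COc1ccccc1O | intermediate
3 | 4-bromo-2-methoxyphenol | COc1cc(Br)ccc1O | intermediate
4 | 4-bromo-2-iodo-6-methoxyphenol | COc1cc(Br)cc(I)c1O | intermediate
5 | 1,2-dimethoxybenzene (veratrole) | COc1ccccc1OC | intermediate
6 | (2,3-dimethoxyphenyl)lithium | [Li]c1cccc(OC)c1OC | intermediate
7 | dimethyl (2,3-dimethoxyphenyl)boronate | COB(OC)c1cccc(OC)c1OC | intermediate
8 | 2,3-dimethoxyphenol | COc1cccc(O)c1OC | intermediate
9 | triisopropyl(2,3-dimethoxyphenoxy)silane | COc1cccc(O[Si](C(C)C)(C(C)C)C(C)C)c1OC | intermediate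
10 | (E)-1-bromoprop-1-ene | C/C=C/Br | starting material
11 | 2-[3,4-dimethoxy-5-(triisopropylsilyloxy)phenyl]-4,4,5,5-tetramethyl-1,3,2-dioxaborolane | CC1(C)OB(OC1(C)C)c1cc(O[Si](C(C)C)(C(C)C)C(C)C)c(OC)c(OC)c1 | intermediate
12 | triisopropyl{2,3-dimethoxy-5-[(E)-prop-1-en-1-yl]phenoxy}silane | C/C=C/c1cc(O[Si](C(C)C)(C(C)C)C(C)C)c(OC)c(OC)c1 | intermediate
13 | {5-[(2S,3S)-5-bromo-7-methoxy-3-methyl-2,3-dihydro-1-benzofuran-2-yl]-2,3-dimethoxyphenoxy}triisopropylsilane | Brc1cc(OC)c2c(c1)[C@H](C)[C@@H](c1cc(O[Si](C(C)C)(C(C)C)C(C)C)c(OC)c(OC)c1)O2 | intermediate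
14 | (E)-prop-1-en-1-ylboronic acid | C/C=C/B(O)O | starting material
15 | {2,3-dimethoxy-5-[(2S,3S)-7-methoxy-3-methyl-5-((E)-prop-1-en-1-yl)-2,3-dihydro-1-benzofuran-2-yl]phenoxy}triisopropylsilane | C/C=C/c1cc(OC)c2c(c1)[C@H](C)[C@@H](c1cc(O[Si](C(C)C)(C(C)C)C(C)C)c(OC)c(OC)c1)O2 | intermediate
16 | 5-[(2S,3S)-7-methoxy-3-methyl-5-((E)-prop-1-en-1-yl)-2,3-dihydro-1-benzofuran-2-yl]-2,3-dimethoxyphenol (CNP0299956.1) | C/C=C/c1cc(OC)c2c(c1)[C@H](C)[C@@H](c1cc(O)c(OC)c(OC)c1)O2 | target

**Step count**
Total steps: 9. Longest linear sequence: 6 (steps 4, 5, 6, 7, 8, 9 from catechol). The other branch (steps 1, 2, 3) joins at step 8.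

**Steps most likely to fail**

Step 8 (the proposed new annulation). Likely failure modes are β-hydride elimination to the 1,2-diarylpropene, low enantioselectivity, loss of trans selectivity through epimerisation or outer-sphere attack at the η3-benzyl stage, and competing insertion into C–Br. The fallback uses known chemistry, sets out from 12 and 4 and comes back at 13.
- Cross-metathesis of 12 with dimethyl (Z)-but-2-ene-1,4-diyl dicarbonate (second-generation Grubbs catalyst, RuCl2(=CHPh)(H2IMes)(PCy3), CH2Cl2, 40 °C) gives (E)-3-[3,4-dimethoxy-5-(triisopropylsilyloxy)phenyl]prop-2-en-1-yl methyl carbonate F1.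
- Iridium-catalysed enantioselective allylic etherification of F1 with the sodium phenoxide of 4 ([Ir(cod)Cl]2, binaphthol-based bis(1-phenylethyl)amine phosphoramidite, THF, 50 °C; ligand antipode chosen for the S ether) sets C2 and gives the branched ether triisopropyl{5-[(1S)-1-(4-bromo-2-iodo-6-methoxyphenoxy)prop-2-en-1-yl]-2,3-dimethoxyphenoxy}silane F2.
- A 5-exo-trig aryl radical cyclisation of F2 (Bu3SnH, AIBN, benzene, 80 °C, slow addition) reacts at C–I in preference to C–Br, forms C3–C3a and turns the terminal CH2 into the 3-methyl group. The substituent at C2 directs the new centre trans, which gives 13.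

Step 7 (one-pot C–H borylation/Suzuki coupling). Likely failure modes are boron hydride and iridium residues disturbing the palladium stage, loss of the volatile bromide 10, and erosion of E purity. The fallback sets out from 11, now isolated by filtration through silica, and comes back at 12.
- Palladium-catalysed allylation of 11 with allyl bromide (Pd(PPh3)4, K2CO3, THF/H2O, 60 °C) gives triisopropyl[2,3-dimethoxy-5-(prop-2-en-1-yl)phenoxy]silane F3.
- Double-bond migration into conjugation (RuHCl(CO)(PPh3)3, 2 mol%, toluene, 80 °C) gives the thermodynamically favoured (E)-propenyl compound 12, as in the eugenol to isoeugenol isomerisation.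

Step 1 (mono-methylation of catechol). The likely failure is a statistical mixture of catechol, guaiacol and veratrole with a modest yield. The fallback sets out from 5 (made in step 4) and comes back at 2.
- Selective mono-demethylation of 5 with NaSEt (DMF, 130 °C) stops cleanly after one methyl group, because the phenoxide formed deactivates the second ether. No compound outside the list is made on this way (none F0).

**Further compounds**
F1 | step 8 | (E)-3-[3,4-dimethoxy-5-(triisopropylsilyloxy)phenyl]prop-2-en-1-yl methyl carbonate | COC(=O)OC/C=C/c1cc(O[Si](C(C)C)(C(C)C)C(C)C)c(OC)c(OC)c1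
F2 | step 8 | triisopropyl{5-[(1S)-1-(4-bromo-2-iodo-6-methoxyphenoxy)prop-2-en-1-yl]-2,3-dimethoxyphenoxy}silane | C=C[C@@H](c1cc(O[Si](C(C)C)(C(C)C)C(C)C)c(OC)c(OC)c1)Oc1c(I)cc(Br)cc1OC
F3 | step 7 | triisopropyl[2,3-dimethoxy-5-(prop-2-en-1-yl)phenoxy]silane | C=CCc1cc(O[Si](C(C)C)(C(C)C)C(C)C)c(OC)c(OC)c1
F0 | step 1 | none | none
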